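South-west and south differed in their time of reading, 20 h against 40 h, so I needed the moment at which the lead changes hands.

    substrate + coupling partner → intermediate A (k1 = 0.28 /M/h)
    target ⇌ isomer of the product (K2 = 22, k2 = 0.55 /h)
    coupling partner + intermediate A → target (k3 = 0.26 /M/h)
    substrate → intermediate B (k4 = 0.27 /h)
    intermediate B → side product (k5 = 0.032 /h)

| flask | substrate | coupling partner | time |
|---|---|---|---|
| south-west | 0.12 M | 4.00 equiv | 20 h |
| south | 0.12 M | 4.00 equiv | 40 h |

- which of these there is most of at the end, counted by the substrate in it, south-west (intermediate A / isomer of the product / side product / intermediate B / target)
- which of these there is most of at the end, counted by the substrate in it, south (intermediate A / isomer of the product / side product / intermediate B / target)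
- how much there is at the end of the one of these that leads, in percent of the substrate charged: south-west
- how much there is at the end of the one of these that leads, in percent of the substrate charged: south

I held [coupling partner] at its charge of 0.480 M, which made the loss of substrate pseudo-first-order with constant 0.404 /h and mean life 2.47 h. On that reckoning 66.8% of the substrate went to intermediate B. Because this mean life is shorter than the 22 h half-life of intermediate B, I treated intermediate B as formed after that delay and then decaying to side product. Delay plus half-life gave 24.1 h, the crossing time, the moment when side product draws level with intermediate B.

South-west was read earlier than that, so I put intermediate B ahead at 38.1%. South was read later, so I put side product ahead at 46.7%. I gave the branch through intermediate A 33.2%, less than either figure.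

The forecast gave intermediate B at 38.5% (36.5% to 40.5%) for south-west and side product at 47% (44.5% to 49.5%) for south, slightly above my figures : “B leads at 20 h; side product leads at 40 h”.

The simulation gave intermediate B at 38.9% in south-west and side product at 47.3% in south. South held 38.9% of intermediate B and 28.9% of side product at 20.0 h, as south-west did at its reading. The same charge stopped at 10 h lies before the crossing time of 24.1 h, so intermediate B should lead there, at 52.5% by the same reckoning. That flask held 14.3% of side product and 52.2% of intermediate B.

The numbers of this flask are those of an exercise; what happens was integrated by code.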